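## Retrosynthetic overview

1. The benzylic quaternary carbon is made last among the C–C bonds: Markovnikov MHAT/Ni hydrobenzylation of an exocyclic methylene on a preformed trans-decalin, using a benzylic bromide made from methyl 4-hydroxybenzoate.
2. The other exocyclic methylene is carried through that radical step as a Peterson β-hydroxysilane and released in the final step.
3. The decalin stereocentres trace back to one catalytic enantioselective conjugate methylation that desymmetrises an achiral, centrosymmetric ene-dione. It sets the angular-methyl quaternary carbon and differentiates the two carbonyls (one becomes an enolate, the other stays a ketone). The ring-fusion H and the secondary methyl follow by thermodynamic control.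
4. Ring order: no ring is built. Both carbocycles are present in purchased decalin-1,5-dione, and the arene is carried intact.

Assumption: decahydronaphthalene-1,5-dione (cis/trans mixture) is a catalogue compound; the ligand antipode that gives the (S)-quaternary centre is the one used.

Locants follow the IUPAC numbering of each compound. The carbon that becomes the benzylic quaternary centre is C-1 in 3–4, C-5 in 5–7 and C-1 of the decalinyl group in 11–12.

## Route

**Step 1**
Reactants: 1, decahydronaphthalene-1,5-dione (cis/trans mixture)
Product: 2, 3,4,7,8-tetrahydronaphthalene-1,5(2H,6H)-dione (Δ4a(8a) ene-dione, achiral, C2h)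
Conditions: Br2 (1.0 equiv), AcOH, 20 °C; then LiBr, Li2CO3, DMF, 100 °C
Reagents that add atoms: none
Why: α-Bromination through the more substituted (ring-fusion) enol, then E1cB dehydrobromination (the β-H is α to the second carbonyl), gives the tetrasubstituted ene-dione from either ring-fusion isomer (bromination–dehydrobromination); no stereocentre.

**Step 2**
Reactants: 2, 3,4,7,8-tetrahydronaphthalene-1,5(2H,6H)-dione
Product: 3, (4aS,5S,8aR)-5-hydroxy-4a-methyloctahydronaphthalen-1(2H)-one (trans-fused; OH cis to the angular CH3)
Conditions: AlMe3 (1.5 equiv), CuTC (5 mol %), BINOL-derived phosphoramidite L* (10 mol %), Et2O, −30 °C; then LiAlH4, −78 °C; Rochelle salt; K2CO3, MeOH, rt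
Reagents that add atoms: trimethylaluminium, C[Al](C)C
Why: Proposed new method: enantioselective Cu-catalysed conjugate methylation of a tetrasubstituted ene-1,4-dione. AlMe3 activates one carbonyl and the chiral Cu(I)–phosphoramidite delivers CH3 to its β-carbon; the two alkene carbons are homotopic (C2 axis) and the faces enantiotopic, so only π-facial selection is needed, as in the closest known reaction, Cu/phosphoramidite–AlMe3 additions to 3-substituted cyclohexenones that form quaternary centres. This sets C4a as S and leaves the remote carbonyl masked as its aluminium enolate, so LiAlH4 reduces only the ketone next to the new quaternary carbon (hydride anti to the angular CH3). Enolate protonation and equilibration then give the trans ring fusion.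

**Step 3**
Reactants: 3, (4aS,5S,8aR)-5-hydroxy-4a-methyloctahydronaphthalen-1(2H)-one
Product: 4, (2S,4aS,5S,8aR)-5-hydroxy-2,4a-dimethyloctahydronaphthalen-1(2H)-one
Conditions: LDA (2.2 equiv), THF, −78 °C; MeI, −78 → −20 °C; then NaOMe, MeOH, rt
Reagents that add atoms: iodomethane, CI
Why: LDA removes the less hindered C2–H (kinetic enolate; the ring-fusion C–H next to the quaternary carbon is not touched) and MeI alkylates it (enolate alkylation). Base equilibration then places the methyl equatorial (2S) on the trans-fused ketone, the expected thermodynamic arrangement for 4a-methyl-1-decalones (cf. 5α-6-oxo steroids).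

**Step 4**
Reactants: 4, (2S,4aS,5S,8aR)-5-hydroxy-2,4a-dimethyloctahydronaphthalen-1(2H)-one
Product: 5, (1S,4aS,6S,8aS)-6,8a-dimethyl-5-methylidenedecahydronaphthalen-1-ol
Conditions: Zn, CH2Br2, TiCl4, THF/CH2Cl2, 0 °C → rt
Reagents that add atoms: dibromomethane, BrCBr
Why: Takai–Lombardo methylenation is non-basic, so the two α-stereocentres are not epimerised before they become non-enolisable; the free hydroxyl is tolerated.

**Step 5**
Reactants: 5, (1S,4aS,6S,8aS)-6,8a-dimethyl-5-methylidenedecahydronaphthalen-1-ol
Product: 6, (4aS,6S,8aS)-6,8a-dimethyl-5-methylideneoctahydronaphthalen-1(2H)-one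
Conditions: Dess–Martin periodinane, NaHCO3, CH2Cl2, rt
Reagents that add atoms: none
Why: Dess–Martin oxidation of the secondary alcohol under neutral conditions leaves the alkene and all stereocentres untouched.

**Step 6**
Reactants: 6, (4aS,6S,8aS)-6,8a-dimethyl-5-methylideneoctahydronaphthalen-1(2H)-one
Product: 7, (4aS,6S,8aS)-6,8a-dimethyl-5-methylidene-1-[(trimethylsilyl)methyl]decahydronaphthalen-1-ol (C-1 configuration inconsequential; CH2SiMe3 expected trans to the 8a-CH3)
Conditions: Me3SiCH2Li, CeCl3, THF, −78 °C
Reagents that add atoms: (trimethylsilyl)methyllithium, [Li]C[Si](C)(C)C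
Why: Organocerium 1,2-addition (first half of a Peterson olefination) to the hindered, enolisable ketone gives a β-hydroxysilane, a masked exocyclic methylene that cannot take part in the MHAT step.

**Step 7**
Reactants: 8, methyl 4-hydroxybenzoate
Product: 9, methyl 3-(bromomethyl)-4-hydroxybenzoate
Conditions: (CH2O)n, HBr (33 % in AcOH), 50 °C
Reagents that add atoms: paraformaldehyde, C=O; hydrogen bromide, Br
Why: Blanc-type bromomethylation (electrophilic aromatic substitution) occurs ortho to the hydroxyl because para is blocked; the ester deactivates the ring enough to favour mono-substitution.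

**Step 8**
Reactants: 9, methyl 3-(bromomethyl)-4-hydroxybenzoate
Product: 10, methyl 4-acetoxy-3-(bromomethyl)benzoate
Conditions: Ac2O, cat. H2SO4, 0 °C → rt
Reagents that add atoms: acetic anhydride, CC(=O)OC(C)=O
Why: Acid-catalysed O-acetylation protects the phenol without base, which would eliminate HBr to an ortho-quinone methide.

**Step 9**
Reactants: 7, (4aS,6S,8aS)-6,8a-dimethyl-5-methylidene-1-[(trimethylsilyl)methyl]decahydronaphthalen-1-ol; 10, methyl 4-acetoxy-3-(bromomethyl)benzoate
Product: 11, methyl 4-acetoxy-3-{[(1R,2S,4aS,8aS)-5-hydroxy-1,2,4a-trimethyl-5-[(trimethylsilyl)methyl]decahydronaphthalen-1-yl]methyl}benzoate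
Conditions: Mn(dpm)3 (cat.), Ni(acac)2 (cat.), PhSiH3, K2CO3, HFIP/1,2-DCE, rt; 10 in excess
Reagents that add atoms: none (H from PhSiH3)
Why: MHAT/Ni dual-catalytic Markovnikov hydrobenzylation: Mn–H transfers H• to the exocyclic CH2 (which becomes the C-1 methyl), and the tertiary radical is coupled with the benzyl bromide through Ni. The new bond forms on the equatorial α-face, anti to the syn-axial angular CH3, giving 1R (CH3 axial, CH2Ar equatorial).

**Step 10**
Reactants: 11, methyl 4-acetoxy-3-{[(1R,2S,4aS,8aS)-5-hydroxy-1,2,4a-trimethyl-5-[(trimethylsilyl)methyl]decahydronaphthalen-1-yl]methyl}benzoate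
Product: 12, dictyoceratin C, methyl 4-hydroxy-3-{[(1R,2S,4aS,8aS)-1,2,4a-trimethyl-5-methylidenedecahydronaphthalen-1-yl]methyl}benzoate
Conditions: KHMDS, THF, 0 °C → rt; then K2CO3, MeOH, rt
Reagents that add atoms: none
Why: The potassium alkoxide undergoes Peterson syn-elimination to give the exocyclic methylene regiospecifically, and methanolysis removes the aryl acetate while the methyl ester is unchanged in MeOH; no stereocentre is affected.

## Compound list

1 | decahydronaphthalene-1,5-dione (cis/trans) | O=C1CCCC2C(=O)CCCC12 | starting material
2 | 3,4,7,8-tetrahydronaphthalene-1,5(2H,6H)-dione | O=C1CCCC2=C1CCCC2=O | intermediate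
3 | (4aS,5S,8aR)-5-hydroxy-4a-methyloctahydronaphthalen-1(2H)-one | O[C@H]1CCC[C@H]2C(=O)CCC[C@]12C | intermediate
4 | (2S,4aS,5S,8aR)-5-hydroxy-2,4a-dimethyloctahydronaphthalen-1(2H)-one | O[C@H]1CCC[C@H]2C(=O)[C@@H](C)CC[C@]12C | intermediate
5 | (1S,4aS,6S,8aS)-6,8a-dimethyl-5-methylidenedecahydronaphthalen-1-ol | O[C@H]1CCC[C@H]2C(=C)[C@@H](C)CC[C@]12C | intermediate
6 | (4aS,6S,8aS)-6,8a-dimethyl-5-methylideneoctahydronaphthalen-1(2H)-one | O=C1CCC[C@H]2C(=C)[C@@H](C)CC[C@]12C | intermediate
7 | (4aS,6S,8aS)-6,8a-dimethyl-5-methylidene-1-[(trimethylsilyl)methyl]decahydronaphthalen-1-ol | C[Si](C)(C)CC1(O)CCC[C@H]2C(=C)[C@@H](C)CC[C@]12C | intermediate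
8 | methyl 4-hydroxybenzoate | COC(=O)c1ccc(O)cc1 | starting material
9 | methyl 3-(bromomethyl)-4-hydroxybenzoate | COC(=O)c1ccc(O)c(CBr)c1 | intermediate
10 | methyl 4-acetoxy-3-(bromomethyl)benzoate | COC(=O)c1ccc(OC(C)=O)c(CBr)c1 | intermediate
11 | methyl 4-acetoxy-3-{[(1R,2S,4aS,8aS)-5-hydroxy-1,2,4a-trimethyl-5-[(trimethylsilyl)methyl]decahydronaphthalen-1-yl]methyl}benzoate | C[Si](C)(C)CC1(O)CCC[C@H]2[C@](C)(Cc3cc(C(=O)OC)ccc3OC(C)=O)[C@@H](C)CC[C@]12C | intermediate
12 | dictyoceratin C | C=C1CCC[C@H]2[C@](C)(Cc3cc(C(=O)OC)ccc3O)[C@@H](C)CC[C@]12C | target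

## Summary

Total steps: 10. Longest linear sequence: 8 (steps 1–6, 9, 10).

Steps most likely to fail:

- **Step 2 (desymmetrising conjugate methylation).** Risks are SET reduction of the ene-dione, low ee on a tetrasubstituted acceptor, or poor chemoselectivity in the in-situ reduction. Fallback: desymmetrise 2 by CBS mono-reduction of one of the two homotopic carbonyls, silylate the resulting carbinol, and add Me2CuLi/TMSCl anti to the OSiR3 group. The quaternary centre is then set by substrate control, and the carbinol is oxidised at the stage of step 5.
- **Step 9 (Ni capture of a very congested tertiary radical).** Risks are simple reduction, olefin isomerisation or benzyl homocoupling. Fallback: generate the same radical without Ni (Fe(acac)3/PhSiH3) and trap it in a Giese-type 1,4-addition to the ortho-quinone methide formed in situ from phenol 9 and base; rearomatisation drives the C–C bond formation.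
- **Step 3 (thermodynamic control of the ring-fusion H and the secondary methyl).** The trans/cis ratio at the ring fusion may be modest. Fallback: fix the ring fusion kinetically before any enolisable ketone exists. Trap the step-2 enolate as the enol triflate, reduce it to the trisubstituted olefin (Pd, HCO2H/Bu3N), and hydroborate–oxidise, which delivers H syn and anti to the angular methyl. Then oxidise to the trans ketone and introduce the methyl via the α-methylene ketone and conjugate reduction rather than by equilibration.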